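The earlier runs and the new flask come from a simulation with made-up constants; the scatter is artificial.

At 0.21 M of substrate against 0.14 M, the summer run read 33.0% target at 3.00 h and the spring flask 33.2% at 3.00 h, much the same share of the charge. So you can read the summer run as the later course of your spring flask. You want a quick number for 10 h, and your hunch is that the spring flask rests once the feed ends.

| flask | substrate | reagent | remark | time |
|---|---|---|---|---|
| spring | 0.14 M | 0.112 M (fed, over 10 h) | the very flask that is asked about, followed so far; the fed solution adds 0.10 times the starting volume |  |
| summer | 0.21 M | 0.112 M (fed, over 10 h) | run made earlier; the fed solution adds 0.10 times the starting volume |  |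
| flask | 0.14 M | 0.112 M (fed, over 10 h) | the fed solution adds 0.10 times the starting volume | 10 h |

| run | time / h | target / % | over-reaction product / % |
|---|---|---|---|
| spring | 0.667 | 13.1 | 1.2 |
| spring | 1.33 | 22.9 | 3.5 |
| spring | 2.00 | 28.1 | 7.4 |
| spring | 2.50 | 31.8 | 10.6 |
| spring | 3.00 | 33.2 | 13.8 |
| summer | 1.33 | 23.0 | 3.6 |
| summer | 3.00 | 33.0 | 13.4 |
| summer | 4.00 | 34.3 | 20.3 |
| summer | 6.00 | 31.5 | 34.0 |
| summer | 8.00 | 26.0 | 45.8 |

(each reading ± 0.3 percentage points)

- amounts are per litre of the starting volume; all of the dose is in the solution fed
- the reaction counts as stopped when no species that holds the substrate changes by six tenths of a point or more over the second half of the time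

* why nothing more happens at 10 h, or that something still does (all of the substrate has reacted / it is still moving / forward and back rates have come level / the reagent has run out first)
* the target standing at 10 h, as a percentage of the substrate charged
* the over-reaction product standing at 10 h, as a percentage of the substrate charged
* the intermediate A standing at 10 h, as a percentage of the substrate charged

Ask first where the target is heading. In the summer run it fell from 34.3% at 4.00 h to 26.0% at 8.00 h, so it is a way station. From 6.00 h to 8.00 h the over-reaction product gained 12 percentage points while the target averaged 28.7%. That gives 0.205 /h, a reading I carry as the drain constant, a first-order rate constant: over-reaction product gained per hour for each part of target standing.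

Let the target of that last summer reading decay at the constant with nothing fed in, and 16.7% of the charge passes over in 5.00 h, far beyond the stopping limit. My reckoning therefore goes against your hunch, though it gives a direction and no standing values.

Those come from the forecast: it is still moving, target 19.7%, over-reaction product 55.4%, intermediate A 18%, and in its words “the reaction has not stopped”.

The flask gives it is still moving, with target 21.0%, over-reaction product 55.7% and intermediate A 5.75%.

    substrate ⇌ intermediate A (K = 0.670, k = 2.00 × 10⁻⁵ /s)
    reagent + intermediate C → side product B (k = 0.00600 /M/s)
    target → over-reaction product (k = 5.70 × 10⁻⁵ /s)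
    substrate + intermediate A → side product C (k = 1.30 × 10⁻⁵ /M/s)
    intermediate A ⇌ intermediate C (K = 2.40, k = 1.60 × 10⁻⁵ /s)
    substrate → target (k = 6.70 × 10⁻⁵ /s)
    substrate + reagent ⇌ intermediate B (K = 2.80 /M, k = 8.70 × 10⁻⁴ /M/s)
    reagent + intermediate A → side product A (k = 2.90 × 10⁻⁴ /M/s)
    2 reagent → homo dimer (k = 7.90 × 10⁻⁵ /M/s)

Intermediate A stands 12 points below the forecast, and beside it the flask holds side product A at 3.68% and side product B at 4.35%. With target at 33.5% after 5.00 h and 21.0% after 10.0 h, the drain constant gives 27.9% for that stretch, and the over-reaction product rose 28 points. Read at 25 h, the same flask holds over-reaction product at 83.5% and target at 2.52%; let that target decay at the constant, leaving out what still feeds it, and in 5.00 h it hands over 1.62% of the charge.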